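The plan cuts the C2–C3 bond of the dihydrofuran ring (benzofuran numbering). C3 carries a hydroxyl group and C2 the isopropenyl group, so the ring hides a homoallylic alcohol: an allylboron unit hung on O1 can add through its O-bearing carbon to a formyl group on C3a. This single operation forms C2–C3, closes the O1–C2–C3–C3a–C7a ring, creates the isopropenyl group and sets both stereocentres, trans from the E enol ether and (2S,3R) from a chiral phosphoric acid. The precursor is a benzaldehyde whose ortho oxygen is the enol-ether end of an (E)-2-methylallyl pinacol boronate; it is released from its dimethyl acetal only just before use. Acylation with the (Z)-acid and desilylation complete the synthesis.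

Key step: step 10

Assumption: the facial preference of the BINOL-derived phosphoric acid is carried over from intermolecular allylborations of aryl aldehydes, where the (R)-acid leads to Re-face addition; the (S)-acid is therefore specified for the Si-face addition needed here, and its enantiomer would be used if the tethered case ran the other way.

Abbreviations: TBSO = tert-butyldimethylsilyloxy; Bpin = 4,4,5,5-tetramethyl-1,3,2-dioxaborolan-2-yl.

Step 1
Reactants: 1 5-bromo-2,4-dihydroxybenzaldehyde
Product: 2 5-bromo-4-(TBSO)-2-hydroxybenzaldehyde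
Conditions: TBSCl (1.05 equiv), imidazole, CH2Cl2, 0 °C
Reagents that add atoms: tert-butyldimethylsilyl chloride, CC(C)(C)[Si](C)(C)Cl
Why: Selective O-silylation, because the 2-hydroxyl is held in a hydrogen bond to the formyl oxygen while the free, more acidic 4-hydroxyl para to the aldehyde takes up the one equivalent of silyl chloride.

Step 2
Reactants: 2 5-bromo-4-(TBSO)-2-hydroxybenzaldehyde
Product: 4 5-acetyl-4-(TBSO)-2-hydroxybenzaldehyde, via ethoxyvinyl arene 3 (not isolated)
Conditions: tributyl(1-ethoxyvinyl)stannane, PdCl2(PPh3)2 (5 mol%), toluene, 100 °C; then 1 M HCl, THF, rt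
Reagents that add atoms: tributyl(1-ethoxyvinyl)stannane, CCCC[Sn](CCCC)(CCCC)C(=C)OCC; water, O
Why: Stille coupling of the aryl bromide with an acetyl anion equivalent that tolerates the free phenol and the aldehyde, followed by acid hydrolysis of enol ether 3 to the methyl ketone.

Step 3
Reactants: 4 5-acetyl-4-(TBSO)-2-hydroxybenzaldehyde
Product: 5 1-[2-(TBSO)-5-(dimethoxymethyl)-4-hydroxyphenyl]ethanone
Conditions: HC(OMe)3, MeOH, pyridinium p-toluenesulfonate (5 mol%), rt; Et3N, evaporate, use crude
Reagents that add atoms: trimethyl orthoformate, COC(OC)OC; methanol, CO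
Why: Acid-catalysed acetalisation with orthoformate as water scavenger masks the aldehyde, which reacts much faster than the conjugated ortho-silyloxy aryl ketone, so that the formyl group meets neither hydride nor the allylboron unit before step 9; the product is used crude because the neighbouring phenol makes this acetal labile.

Step 4
Reactants: 6 (E)-3-ethoxy-2-methylprop-2-enal (3-ethoxymethacrolein)
Product: 8 (E)-2-methyl-3-oxoprop-1-en-1-yl 4-methylbenzenesulfonate, via sodium enolate 7 (not isolated)
Conditions: NaOH (1.0 equiv), H2O, rt; evaporate to dryness; p-toluenesulfonyl chloride, MeCN, 0 °C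
Reagents that add atoms: sodium hydroxide, [Na+].[OH-]; p-toluenesulfonyl chloride, Cc1ccc(cc1)S(=O)(=O)Cl
Why: Addition–elimination of hydroxide on the β-ethoxy enal gives the stable enolate of methylmalondialdehyde, and O-sulfonylation of this 1,3-dicarbonyl enolate (enol tosylate formation) replaces the poor ethoxide leaving group by tosylate.

Step 5
Reactants: 5 1-[2-(TBSO)-5-(dimethoxymethyl)-4-hydroxyphenyl]ethanone; 8 (E)-2-methyl-3-oxoprop-1-en-1-yl 4-methylbenzenesulfonate
Product: 9 (E)-3-[4-acetyl-5-(TBSO)-2-(dimethoxymethyl)phenoxy]-2-methylprop-2-enal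
Conditions: Et3N (1.5 equiv), DABCO (10 mol%), CH2Cl2, 0 °C to rt
Reagents that add atoms: none
Why: Vinylic substitution by conjugate addition and β-elimination, relayed by DABCO, is downhill because tosylate leaves far better than this acidic aryloxide (direct exchange of the ethoxy group of 6 would be uphill), and reversible addition leaves the more stable E isomer with aryloxy trans to formyl.

Step 6
Reactants: 9 (E)-3-[4-acetyl-5-(TBSO)-2-(dimethoxymethyl)phenoxy]-2-methylprop-2-enal
Product: 10 1-[2-(TBSO)-5-(dimethoxymethyl)-4-{[(E)-3-hydroxy-2-methylprop-1-en-1-yl]oxy}phenyl]ethanone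
Conditions: LiAlH(OtBu)3 (1.2 equiv), THF, −78 to −40 °C; aqueous potassium sodium tartrate
Reagents that add atoms: none
Why: Chemoselective 1,2-reduction of the aldehyde by a bulky, mild alkoxyaluminium hydride, which leaves the hindered aryl ketone alone at low temperature and, in an aprotic medium, does not cleave the vinylogous aryl formate; the alkene geometry is untouched.

Step 7
Reactants: 10 1-[2-(TBSO)-5-(dimethoxymethyl)-4-{[(E)-3-hydroxy-2-methylprop-1-en-1-yl]oxy}phenyl]ethanone
Product: 11 (E)-3-[4-acetyl-5-(TBSO)-2-(dimethoxymethyl)phenoxy]-2-methylprop-2-en-1-yl methyl carbonate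
Conditions: ClCO2Me, pyridine, CH2Cl2, 0 °C
Reagents that add atoms: methyl chloroformate, COC(=O)Cl
Why: Standard acylation of a primary allylic alcohol with a chloroformate gives the allylic carbonate that palladium can ionise.

Step 8
Reactants: 11 (E)-3-[4-acetyl-5-(TBSO)-2-(dimethoxymethyl)phenoxy]-2-methylprop-2-en-1-yl methyl carbonate; 12 bis(pinacolato)diboron
Product: 13 1-[2-(TBSO)-5-(dimethoxymethyl)-4-{[(E)-2-methyl-3-(Bpin)prop-1-en-1-yl]oxy}phenyl]ethanone
Conditions: Pd2(dba)3 (2.5 mol%), DMSO, 50 °C
Reagents that add atoms: none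
Why: Palladium-catalysed borylation of an allylic carbonate with a diboron reagent: zerovalent palladium forms the η3-allyl complex, the methoxide released with CO2 activates the diboron, and boron goes to the less hindered CH2 terminus with the E enol ether retained (syn allyl complex), while the acetal and the ketone are inert to the allylboronate.

Step 9
Reactants: 13 1-[2-(TBSO)-5-(dimethoxymethyl)-4-{[(E)-2-methyl-3-(Bpin)prop-1-en-1-yl]oxy}phenyl]ethanone
Product: 14 5-acetyl-4-(TBSO)-2-{[(E)-2-methyl-3-(Bpin)prop-1-en-1-yl]oxy}benzaldehyde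
Conditions: silica gel wetted with 10% aqueous oxalic acid, CH2Cl2, 0 °C; cold filtration through NaHCO3/Na2SO4; concentrate below 0 °C, use at once
Reagents that add atoms: water, O
Why: Acetal hydrolysis of a 2,4-dioxygenated benzaldehyde dimethyl acetal is fast with a weak heterogeneous acid in the cold, which spares the silyl ether, the electron-poor aryl enol ether and the allylic C–B bond; the aldehyde is kept cold and used immediately because it carries its own allylating group.

Step 10
Reactants: 14 5-acetyl-4-(TBSO)-2-{[(E)-2-methyl-3-(Bpin)prop-1-en-1-yl]oxy}benzaldehyde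
Product: 16 1-[(2S,3R)-6-(TBSO)-3-hydroxy-2-(prop-1-en-2-yl)-2,3-dihydro-1-benzofuran-5-yl]ethanone (trans), via pinacol borate 15 (not isolated)
Conditions: (S)-TRIP [(S)-3,3′-bis(2,4,6-triisopropylphenyl)-1,1′-binaphthyl-2,2′-diyl hydrogen phosphate] (10 mol%), 4 Å molecular sieves, toluene, −40 °C; then Et3N, aqueous NaHCO3
Reagents that add atoms: none
Why: Proposed new method: boron binds the formyl oxygen and the O-bearing γ-carbon of the allylboronate adds to the aldehyde through a closed six-membered chair (Zimmerman–Traxler) transition state with allyl transposition, which forms C2–C3 and turns the C(Me)–CH2B end into the isopropenyl group, while the phosphoric acid is expected to accelerate this path by hydrogen bonding to a boronate oxygen. The closest known reaction types are the chiral phosphoric acid-catalysed allylboration of aryl aldehydes with allyl and crotyl pinacol boronates and the thermal intramolecular γ-alkoxyallylboration that gives trans-2-vinyl-3-hydroxy cyclic ethers; their combination on an aryl enol ether is the untested part. The O1–C2–C3–C3a–C7a ring closes in the 5-exo-trig mode at the formyl carbon, fused to the chair. The trans relation of C2 and C3 follows from the E enol ether, which puts the aryloxy oxygen and the aryl carbon both equatorial (anti adduct), and the absolute configuration (3R and with it 2S) from the (S)-acid, which should direct the addition to the Si face of the formyl group. The step needs the aldehyde to react in preference to the acetyl ketone and the catalysed path to outrun the racemic thermal one: the ortho tether reaches only the formyl group, and the bulky pinacol ester, the β-methyl branch, the electron-rich aldehyde and the low temperature hold the uncatalysed closure back. Basic aqueous work-up cleaves borate 15 without exposing the acid-labile benzylic alcohol to the catalyst at room temperature.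

Step 11
Reactants: 17 but-2-yn-1-ol
Product: 18 (Z)-2-(tributylstannyl)but-2-en-1-ol
Conditions: Bu3SnH (1.1 equiv), [(C5Me5)RuCl]4 (1.25 mol%), CH2Cl2, rt
Reagents that add atoms: tributyltin hydride, CCCC[SnH](CCCC)CCCC
Why: Ruthenium-catalysed, hydroxyl-directed trans-hydrostannation of a propargylic alcohol puts tin on the alkyne carbon next to the hydroxyl and adds H and Sn anti, which fixes the Z geometry (methyl cis to tin) of the later angelate-type acid.

Step 12
Reactants: 18 (Z)-2-(tributylstannyl)but-2-en-1-ol
Product: 19 (Z)-2-iodobut-2-en-1-ol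
Conditions: I2 (1.05 equiv), CH2Cl2, 0 °C; aqueous Na2S2O3, KF
Reagents that add atoms: iodine, II
Why: Iododestannylation of an alkenylstannane proceeds with retention of the alkene geometry.

Step 13
Reactants: 19 (Z)-2-iodobut-2-en-1-ol
Product: 20 (Z)-2-(hydroxymethyl)but-2-enoic acid
Conditions: CO (1 atm), Pd(OAc)2 (5 mol%), PPh3 (10 mol%), Et3N (3 equiv), DMF/H2O, 50 °C; then 1 M HCl
Reagents that add atoms: carbon monoxide, [C-]#[O+]; water, O
Why: Palladium-catalysed hydroxycarbonylation of the alkenyl iodide (oxidative addition, CO insertion, hydrolysis of the acylpalladium) keeps the alkene geometry, and any α-alkylidene β-lactone formed through the neighbouring hydroxyl is opened by the aqueous base to the same hydroxy acid.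

Step 14
Reactants: 20 (Z)-2-(hydroxymethyl)but-2-enoic acid
Product: 22 (Z)-2-(acetoxymethyl)but-2-enoic acid, via acetic mixed anhydride 21 (not isolated)
Conditions: Ac2O (2.5 equiv), pyridine, CH2Cl2, 0 °C to rt; then H2O, THF, rt
Reagents that add atoms: acetic anhydride, CC(=O)OC(C)=O
Why: O-Acetylation of the primary alcohol; the mixed anhydride 21 formed at the carboxyl group is hydrolysed back to the free acid by water.

Step 15
Reactants: 16 1-[(2S,3R)-6-(TBSO)-3-hydroxy-2-(prop-1-en-2-yl)-2,3-dihydro-1-benzofuran-5-yl]ethanone; 22 (Z)-2-(acetoxymethyl)but-2-enoic acid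
Product: 24 (2S,3R)-5-acetyl-6-(TBSO)-2-(prop-1-en-2-yl)-2,3-dihydro-1-benzofuran-3-yl (Z)-2-(acetoxymethyl)but-2-enoate, via trichlorobenzoyl mixed anhydride 23 (not isolated)
Conditions: 22, 2,4,6-trichlorobenzoyl chloride, Et3N, toluene, 0 °C; then 16, DMAP (0.2 equiv), 0 °C to rt
Reagents that add atoms: none
Why: Yamaguchi esterification, in which the hindered aryl carbonyl of 23 steers the benzylic alcohol to the side-chain acyl group under basic conditions that neither ionise nor dehydrate the carbinol; C3 keeps its configuration because its C–O bond is not broken, and low temperature with little DMAP limits Z to E drift.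

Step 16
Reactants: 24 (2S,3R)-5-acetyl-6-(TBSO)-2-(prop-1-en-2-yl)-2,3-dihydro-1-benzofuran-3-yl (Z)-2-(acetoxymethyl)but-2-enoate
Product: 25 (2S,3R)-5-acetyl-6-hydroxy-2-(prop-1-en-2-yl)-2,3-dihydro-1-benzofuran-3-yl (Z)-2-(acetoxymethyl)but-2-enoate (CNP0193314.2)
Conditions: Bu4NF (1.1 equiv), AcOH (1.5 equiv), THF, 0 °C
Reagents that add atoms: none
Why: Fluoride cleavage of the aryl silyl ether (activated by the ortho acetyl group) under acetic acid buffering, which protonates the phenoxide at once so that it cannot expel the para-benzylic carboxylate, cleave the acetate or isomerise the ester.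

Compound list
1 | 5-bromo-2,4-dihydroxybenzaldehyde | O=Cc1cc(Br)c(O)cc1O | starting material
2 | 5-bromo-4-(tert-butyldimethylsilyloxy)-2-hydroxybenzaldehyde | O=Cc1cc(Br)c(O[Si](C)(C)C(C)(C)C)cc1O | intermediate
3 | 4-(tert-butyldimethylsilyloxy)-5-(1-ethoxyvinyl)-2-hydroxybenzaldehyde | C=C(OCC)c1cc(C=O)c(O)cc1O[Si](C)(C)C(C)(C)C | intermediate
4 | 5-acetyl-4-(tert-butyldimethylsilyloxy)-2-hydroxybenzaldehyde | CC(=O)c1cc(C=O)c(O)cc1O[Si](C)(C)C(C)(C)C | intermediate
5 | 1-[2-(tert-butyldimethylsilyloxy)-5-(dimethoxymethyl)-4-hydroxyphenyl]ethanone | CC(=O)c1cc(C(OC)OC)c(O)cc1O[Si](C)(C)C(C)(C)C | intermediate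
6 | (E)-3-ethoxy-2-methylprop-2-enal (3-ethoxymethacrolein) | CCO/C=C(\C)C=O | starting material
7 | sodium (E)-2-methyl-3-oxoprop-1-en-1-olate | [Na+].[O-]/C=C(\C)C=O | intermediate
8 | (E)-2-methyl-3-oxoprop-1-en-1-yl 4-methylbenzenesulfonate | Cc1ccc(cc1)S(=O)(=O)O/C=C(\C)C=O | intermediate
9 | (E)-3-[4-acetyl-5-(tert-butyldimethylsilyloxy)-2-(dimethoxymethyl)phenoxy]-2-methylprop-2-enal | CC(=O)c1cc(C(OC)OC)c(O/C=C(\C)C=O)cc1O[Si](C)(C)C(C)(C)C | intermediate
10 | 1-[2-(tert-butyldimethylsilyloxy)-5-(dimethoxymethyl)-4-{[(E)-3-hydroxy-2-methylprop-1-en-1-yl]oxy}phenyl]ethanone | CC(=O)c1cc(C(OC)OC)c(O/C=C(\C)CO)cc1O[Si](C)(C)C(C)(C)C | intermediate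
11 | (E)-3-[4-acetyl-5-(tert-butyldimethylsilyloxy)-2-(dimethoxymethyl)phenoxy]-2-methylprop-2-en-1-yl methyl carbonate | CC(=O)c1cc(C(OC)OC)c(O/C=C(\C)COC(=O)OC)cc1O[Si](C)(C)C(C)(C)C | intermediate
12 | bis(pinacolato)diboron | CC1(C)OB(OC1(C)C)B1OC(C)(C)C(C)(C)O1 | starting material
13 | 1-[2-(tert-butyldimethylsilyloxy)-5-(dimethoxymethyl)-4-{[(E)-2-methyl-3-(4,4,5,5-tetramethyl-1,3,2-dioxaborolan-2-yl)prop-1-en-1-yl]oxy}phenyl]ethanone | CC(=O)c1cc(C(OC)OC)c(O/C=C(\C)CB2OC(C)(C)C(C)(C)O2)cc1O[Si](C)(C)C(C)(C)C | intermediate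
14 | 5-acetyl-4-(tert-butyldimethylsilyloxy)-2-{[(E)-2-methyl-3-(4,4,5,5-tetramethyl-1,3,2-dioxaborolan-2-yl)prop-1-en-1-yl]oxy}benzaldehyde | CC(=O)c1cc(C=O)c(O/C=C(\C)CB2OC(C)(C)C(C)(C)O2)cc1O[Si](C)(C)C(C)(C)C | intermediate
15 | 1-[(2S,3R)-6-(tert-butyldimethylsilyloxy)-2-(prop-1-en-2-yl)-3-(4,4,5,5-tetramethyl-1,3,2-dioxaborolan-2-yloxy)-2,3-dihydro-1-benzofuran-5-yl]ethanone | C=C(C)[C@@H]1Oc2cc(O[Si](C)(C)C(C)(C)C)c(C(C)=O)cc2[C@H]1OB1OC(C)(C)C(C)(C)O1 | intermediate
16 | 1-[(2S,3R)-6-(tert-butyldimethylsilyloxy)-3-hydroxy-2-(prop-1-en-2-yl)-2,3-dihydro-1-benzofuran-5-yl]ethanone (trans) | C=C(C)[C@@H]1Oc2cc(O[Si](C)(C)C(C)(C)C)c(C(C)=O)cc2[C@H]1O | intermediate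
17 | but-2-yn-1-ol | CC#CCO | starting material
18 | (Z)-2-(tributylstannyl)but-2-en-1-ol | C/C=C(/CO)[Sn](CCCC)(CCCC)CCCC | intermediate
19 | (Z)-2-iodobut-2-en-1-ol | C/C=C(/CO)I | intermediate
20 | (Z)-2-(hydroxymethyl)but-2-enoic acid | C/C=C(/CO)C(=O)O | intermediate
21 | acetic (Z)-2-(acetoxymethyl)but-2-enoic anhydride | C/C=C(/COC(C)=O)C(=O)OC(C)=O | intermediate
22 | (Z)-2-(acetoxymethyl)but-2-enoic acid | C/C=C(/COC(C)=O)C(=O)O | intermediate
23 | (Z)-2-(acetoxymethyl)but-2-enoic 2,4,6-trichlorobenzoic anhydride | C/C=C(/COC(C)=O)C(=O)OC(=O)c1c(Cl)cc(Cl)cc1Cl | intermediate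
24 | (2S,3R)-5-acetyl-6-(tert-butyldimethylsilyloxy)-2-(prop-1-en-2-yl)-2,3-dihydro-1-benzofuran-3-yl (Z)-2-(acetoxymethyl)but-2-enoate | C=C(C)[C@@H]1Oc2cc(O[Si](C)(C)C(C)(C)C)c(C(C)=O)cc2[C@H]1OC(=O)/C(=C\C)COC(C)=O | intermediate
25 | (2S,3R)-5-acetyl-6-hydroxy-2-(prop-1-en-2-yl)-2,3-dihydro-1-benzofuran-3-yl (Z)-2-(acetoxymethyl)but-2-enoate | C=C(C)[C@@H]1Oc2cc(O)c(C(C)=O)cc2[C@H]1OC(=O)/C(=C\C)COC(C)=O | target

Total step count: 16. Longest linear sequence: 11 steps (steps 1, 2, 3, 5, 6, 7, 8, 9, 10, 15, 16).

Steps most likely to fail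

Step 10. The uncatalysed, racemic closure may run ahead of the catalysed one, possibly already while 14 is being handled after step 9. The acid may also discriminate the two formyl faces poorly in the tethered transition state. Either way 16 would arrive trans but with low enantiomeric purity. The fallback moves absolute control from catalysis to resolution. Setting out from 14, the aldehyde is left in toluene at room temperature without acid, the known thermal manifold of intramolecular allylboration, to give the racemic trans borate F1. Aqueous NaHCO3 converts this into the racemic trans alcohol F2. Lipase-catalysed acetylation (Burkholderia cepacia lipase, vinyl acetate, tert-butyl methyl ether) should then acylate the (2R,3S) enantiomer to the acetate F3, following the usual preference of lipases for secondary benzylic carbinols. The unreacted (2S,3R) alcohol is 16, where the route is rejoined.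

Step 15. Reversible addition of DMAP to the activated acyl group may isomerise the Z double bond to E or expel the allylic acetate (SN2′). If acylation is slow, the carbinol may also eliminate towards the benzofuran. The fallback is an acylation without any nucleophilic catalyst. Setting out from 22 and 16, the acid is converted into its symmetric anhydride F4 (N,N′-dicyclohexylcarbodiimide, CH2Cl2). This is added to the lithium alkoxide of 16 (LiN(SiMe3)2, THF, −78 °C), an anionic acylation that is an established way to attach angelate-type acids without isomerisation. The product is 24.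

Step 5. The phenoxide may attack sulfur instead of the vinylic carbon of 8 (sulfonyl transfer), or the labile acetal of 5 may break down before it is vinylated. The fallback bypasses the enal stage by making the aryl–O–vinyl bond at the alcohol oxidation level. This is an Ullmann-type C–O coupling of 5 with commercial (E)-3-iodo-2-methylprop-2-en-1-ol, OC/C(C)=C/I (CuI, N,N-dimethylglycine, Cs2CO3, dioxane, 60 °C), which keeps the alkene geometry. It sets out from 5 and comes back at alcohol 10, so that steps 4 to 6 are no longer needed.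

Further compounds
F1 | step 10 | racemic trans-1-[6-(tert-butyldimethylsilyloxy)-2-(prop-1-en-2-yl)-3-(4,4,5,5-tetramethyl-1,3,2-dioxaborolan-2-yloxy)-2,3-dihydro-1-benzofuran-5-yl]ethanone | C=C(C)[C@@H]1Oc2cc(O[Si](C)(C)C(C)(C)C)c(C(C)=O)cc2[C@H]1OB1OC(C)(C)C(C)(C)O1.C=C(C)[C@H]1Oc2cc(O[Si](C)(C)C(C)(C)C)c(C(C)=O)cc2[C@@H]1OB1OC(C)(C)C(C)(C)O1
F2 | step 10 | racemic trans-1-[6-(tert-butyldimethylsilyloxy)-3-hydroxy-2-(prop-1-en-2-yl)-2,3-dihydro-1-benzofuran-5-yl]ethanone | C=C(C)[C@@H]1Oc2cc(O[Si](C)(C)C(C)(C)C)c(C(C)=O)cc2[C@H]1O.C=C(C)[C@H]1Oc2cc(O[Si](C)(C)C(C)(C)C)c(C(C)=O)cc2[C@@H]1O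
F3 | step 10 | (2R,3S)-5-acetyl-6-(tert-butyldimethylsilyloxy)-2-(prop-1-en-2-yl)-2,3-dihydro-1-benzofuran-3-yl acetate | C=C(C)[C@H]1Oc2cc(O[Si](C)(C)C(C)(C)C)c(C(C)=O)cc2[C@@H]1OC(C)=O
F4 | step 15 | (Z)-2-(acetoxymethyl)but-2-enoic anhydride (symmetric) | C/C=C(/COC(C)=O)C(=O)OC(=O)/C(=C\C)COC(C)=O
F0 | step 5 | none | none
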